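**Assumption:** the SMILES is read literally: a cis-fused decalin, (4aR,8aS), with the ring-fusion H and the angular methyl on the same face; (2R) at the ester α-carbon; a (3E,5E)-diene. Nerylacetone of high Z purity is taken as a commercial, achiral starting material.

## Retrosynthetic overview

1. Target ⇒ Suzuki–Miyaura disconnection of the diene σ-bond (C4–C5 of the octadienoate): an E alkenyl iodide on the cis-decalin plus an (R,E)-alkenyl boronate that carries the ester α-stereocentre.
2. Alkenyl iodide ⇒ terminal alkyne (carboalumination–iodination) ⇒ allylic bromide + propyne dianion ⇒ tetrasubstituted enoate (enol triflate + methyl cuprate) ⇒ cis-fused bicyclic β-keto ester.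
3. Bicyclic β-keto ester ⇒ acyclic (6Z)-dienyl β-keto ester by one catalytic, enantioselective, proton-initiated cation–olefin bicyclisation. Ring A closes first and ring B second in the same step; the Z alkene becomes the cis ring fusion. The acyclic keto ester comes from nerylacetone and dimethyl carbonate.
4. Alkenyl boronate ⇒ methyl (R)-2-methylbut-3-enoate (cross-metathesis with vinyl boronate) ⇒ methyl 4-bromocrotonate + MeMgBr (copper-catalysed asymmetric allylic alkylation).

## Route

Step 1
Reactants: 1 nerylacetone, (5Z)-6,10-dimethylundeca-5,9-dien-2-one; 2 dimethyl carbonate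
Product: 3 methyl (6Z)-7,11-dimethyl-3-oxododeca-6,10-dienoate
Conditions: NaH (2.2 equiv), THF, 65 °C; then 1 M HCl
Reagents that add atoms: none
Why: Claisen-type C-acylation (carbomethoxylation) at the methyl side of the ketone, driven by irreversible deprotonation of the β-keto ester formed; the Z alkene is untouched and no stereocentre is made.

Step 2
Reactants: 3 methyl (6Z)-7,11-dimethyl-3-oxododeca-6,10-dienoate
Product: 4 methyl (4aR,8aS)-5,5,8a-trimethyl-2-oxodecahydronaphthalene-1-carboxylate (cis-fused; keto/enol and C1-epimer mixture, C1 is erased in step 3)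
Conditions: confined chiral imidodiphosphorimidate (IDPi) Brønsted acid (5 mol %; the enantiomer that gives 4aR,8aS, chosen by screening), (CF3)2CHOH–CH2Cl2, −20 °C
Reagents that add atoms: none
Why: Proposed new method: the confined chiral acid (two 3,3′-diaryl-BINOL units, N-perfluoroalkylsulfonyl imido groups) in the fluorinated alcohol protonates the terminal isopropylidene group of 3 inside its pocket, which is the enantio-determining event. The folded chain then closes ring A and ring B by anti addition across the 6Z alkene, and the enol carbon of the β-keto ester captures the tertiary cation. The Z geometry is thereby translated into the cis ring fusion (Stork–Eschenmoser rule), and the catalyst handedness fixes both ring-fusion centres. O-capture by the ketone is reversible under the acid whereas C-capture is not. The closest known reactions are the IDPi-catalysed protonative cyclisation of all-E homofarnesol-type polyenes that terminate at oxygen, and the racemic SnCl4 cyclisation of geranyl- and neryl-type β-keto esters.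

Step 3
Reactants: 4 methyl (4aR,8aS)-5,5,8a-trimethyl-2-oxodecahydronaphthalene-1-carboxylate
Product: 5 methyl (4aR,8aS)-5,5,8a-trimethyl-2-{[(trifluoromethyl)sulfonyl]oxy}-3,4,4a,5,6,7,8,8a-octahydronaphthalene-1-carboxylate
Conditions: Tf2O, i-Pr2NEt, CH2Cl2, −78 → 0 °C
Reagents that add atoms: triflic anhydride, O=S(=O)(OS(=O)(=O)C(F)(F)F)C(F)(F)F
Why: enol triflate formation: the hydrogen-bonded enol of the β-keto ester is O-sulfonylated regiospecifically at the ring carbonyl, which removes the labile C1 centre and leaves the ring-fusion centres untouched.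

Step 4
Reactants: 5 methyl (4aR,8aS)-5,5,8a-trimethyl-2-{[(trifluoromethyl)sulfonyl]oxy}-3,4,4a,5,6,7,8,8a-octahydronaphthalene-1-carboxylate
Product: 6 methyl (4aR,8aS)-2,5,5,8a-tetramethyl-3,4,4a,5,6,7,8,8a-octahydronaphthalene-1-carboxylate
Conditions: Me2CuLi (from CuBr·SMe2 and MeLi), Et2O–THF, −30 → 0 °C
Reagents that add atoms: lithium dimethylcuprate Me2CuLi, [Li+].C[Cu-]C (made in the flask from methyllithium, [Li]C, and CuBr·SMe2)
Why: Gilman cuprate addition–elimination on the β-triflyloxy enoate (cross-coupling of an enol triflate) replaces OTf by methyl without moving the double bond, so the tetrasubstituted ring alkene is placed regiospecifically.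

Step 5
Reactants: 6 methyl (4aR,8aS)-2,5,5,8a-tetramethyl-3,4,4a,5,6,7,8,8a-octahydronaphthalene-1-carboxylate
Product: 7 [(4aR,8aS)-2,5,5,8a-tetramethyl-3,4,4a,5,6,7,8,8a-octahydronaphthalen-1-yl]methanol
Conditions: i-Bu2AlH (3 equiv), CH2Cl2, −78 → 0 °C; aq. potassium sodium tartrate
Reagents that add atoms: none
Why: 1,2-reduction of the hindered conjugated ester by the aluminium hydride gives the allylic alcohol; no stereocentre is touched.

Step 6
Reactants: 7 [(4aR,8aS)-2,5,5,8a-tetramethyl-3,4,4a,5,6,7,8,8a-octahydronaphthalen-1-yl]methanol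
Product: 8 (4aR,8aS)-1-(bromomethyl)-2,5,5,8a-tetramethyl-3,4,4a,5,6,7,8,8a-octahydronaphthalene
Conditions: PBr3, pyridine (cat.), Et2O, −10 → 0 °C; used crude
Reagents that add atoms: phosphorus tribromide, BrP(Br)Br
Why: SN2-type bromination of a primary allylic alcohol at low temperature; the primary bromide is favoured over the tertiary allylic isomer and the ring alkene stays in place.

Step 7
Reactants: 8 (4aR,8aS)-1-(bromomethyl)-2,5,5,8a-tetramethyl-3,4,4a,5,6,7,8,8a-octahydronaphthalene
Product: 9 (4aR,8aS)-1-(but-3-yn-1-yl)-2,5,5,8a-tetramethyl-3,4,4a,5,6,7,8,8a-octahydronaphthalene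
Conditions: propyne, n-BuLi (2 equiv), TMEDA, Et2O–hexane, −78 → 0 °C; then 8, −78 → 25 °C; H2O
Reagents that add atoms: propyne, CC#C (used as 1,3-dilithiopropyne, [Li]CC#C[Li])
Why: SN2 propargylation: the sp3 carbanion of 1,3-dilithiopropyne alkylates the primary allylic bromide and the acetylide end is protonated on quench, giving the terminal 1,5-enyne directly.

Step 8
Reactants: 9 (4aR,8aS)-1-(but-3-yn-1-yl)-2,5,5,8a-tetramethyl-3,4,4a,5,6,7,8,8a-octahydronaphthalene
Product: 11 (4aR,8aS)-1-[(3E)-4-iodo-3-methylbut-3-en-1-yl]-2,5,5,8a-tetramethyl-3,4,4a,5,6,7,8,8a-octahydronaphthalene, via alkenyl(dimethyl)alane 10 (not isolated)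
Conditions: Me3Al (2.5 equiv), Cp2ZrCl2 (0.25 equiv), CH2Cl2, 0 → 25 °C; then [I][I] in THF, −30 °C
Reagents that add atoms: trimethylaluminium, C[Al](C)C; iodine, [I][I]
Why: Negishi zirconium-catalysed carboalumination adds Me and Al syn across the terminal alkyne with Al at the terminus, and iodinolysis goes with retention, which fixes the E trisubstituted alkene; the tetrasubstituted ring alkene is inert.

Step 9
Reactants: 12 methyl (2E)-4-bromobut-2-enoate
Product: 13 methyl (2R)-2-methylbut-3-enoate
Conditions: MeMgBr (1.2 equiv), CuBr·SMe2 (2 mol %), Taniaphos {1-[α-(dimethylamino)-2-(diphenylphosphino)benzyl]-2-(diphenylphosphino)ferrocene; the enantiomer that gives 2R} (2.4 mol %), CH2Cl2, −75 °C; product kept in solution (volatile)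
Reagents that add atoms: methylmagnesium bromide, C[Mg]Br
Why: copper-catalysed asymmetric allylic alkylation (SN2′) of a 4-bromocrotonate with a Grignard reagent; the chiral ferrocenyl diphosphine on copper controls the face of attack at C2 and sets the R centre from achiral material.

Step 10
Reactants: 13 methyl (2R)-2-methylbut-3-enoate; 14 2-ethenyl-4,4,5,5-tetramethyl-1,3,2-dioxaborolane
Product: 15 methyl (2R,3E)-2-methyl-4-(4,4,5,5-tetramethyl-1,3,2-dioxaborolan-2-yl)but-3-enoate
Conditions: second-generation Grubbs catalyst RuCl2(=CHPh)(PCy3)(H2IMes) (5 mol %), 1,4-benzoquinone (10 mol %), CH2Cl2, 40 °C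
Reagents that add atoms: none
Why: olefin cross-metathesis of the hindered monosubstituted alkene with the vinyl boronate is E-selective and neutral, so the α-centre is kept; benzoquinone suppresses Ru–H alkene migration.

Step 11
Reactants: 11 (4aR,8aS)-1-[(3E)-4-iodo-3-methylbut-3-en-1-yl]-2,5,5,8a-tetramethyl-3,4,4a,5,6,7,8,8a-octahydronaphthalene; 15 methyl (2R,3E)-2-methyl-4-(4,4,5,5-tetramethyl-1,3,2-dioxaborolan-2-yl)but-3-enoate
Product: 16 methyl (2R,3E,5E)-2,6-dimethyl-8-[(4aR,8aS)-2,5,5,8a-tetramethyl-3,4,4a,5,6,7,8,8a-octahydronaphthalen-1-yl]octa-3,5-dienoate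
Conditions: PdCl2(dppf) (5 mol %), K3PO4 (3 M aq.), THF, 25 °C, degassed, short reaction time
Reagents that add atoms: none
Why: Suzuki–Miyaura coupling of an E alkenyl iodide with an E alkenyl boronate is stereoretentive at both alkenes and gives the (3E,5E)-diene; the mild phosphate base at 25 °C is chosen to keep the base-labile α-stereocentre.

## Compound list

1 | nerylacetone, (5Z)-6,10-dimethylundeca-5,9-dien-2-one | CC(=O)CC/C=C(/C)CCC=C(C)C | starting material
2 | dimethyl carbonate | COC(=O)OC | starting material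
3 | methyl (6Z)-7,11-dimethyl-3-oxododeca-6,10-dienoate | COC(=O)CC(=O)CC/C=C(/C)CCC=C(C)C | intermediate
4 | methyl (4aR,8aS)-5,5,8a-trimethyl-2-oxodecahydronaphthalene-1-carboxylate (cis-fused, C1 epimers/enol) | COC(=O)C1C(=O)CC[C@@H]2C(C)(C)CCC[C@]12C | intermediate
5 | methyl (4aR,8aS)-5,5,8a-trimethyl-2-{[(trifluoromethyl)sulfonyl]oxy}-3,4,4a,5,6,7,8,8a-octahydronaphthalene-1-carboxylate | COC(=O)C1=C(OS(=O)(=O)C(F)(F)F)CC[C@@H]2C(C)(C)CCC[C@]12C | intermediate
6 | methyl (4aR,8aS)-2,5,5,8a-tetramethyl-3,4,4a,5,6,7,8,8a-octahydronaphthalene-1-carboxylate | COC(=O)C1=C(C)CC[C@@H]2C(C)(C)CCC[C@]12C | intermediate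
7 | [(4aR,8aS)-2,5,5,8a-tetramethyl-3,4,4a,5,6,7,8,8a-octahydronaphthalen-1-yl]methanol | OCC1=C(C)CC[C@@H]2C(C)(C)CCC[C@]12C | intermediate
8 | (4aR,8aS)-1-(bromomethyl)-2,5,5,8a-tetramethyl-3,4,4a,5,6,7,8,8a-octahydronaphthalene | BrCC1=C(C)CC[C@@H]2C(C)(C)CCC[C@]12C | intermediate
9 | (4aR,8aS)-1-(but-3-yn-1-yl)-2,5,5,8a-tetramethyl-3,4,4a,5,6,7,8,8a-octahydronaphthalene | C#CCCC1=C(C)CC[C@@H]2C(C)(C)CCC[C@]12C | intermediate
10 | dimethyl{(1E)-2-methyl-4-[(4aR,8aS)-2,5,5,8a-tetramethyl-3,4,4a,5,6,7,8,8a-octahydronaphthalen-1-yl]but-1-en-1-yl}alumane | C[Al](C)/C=C(\C)CCC1=C(C)CC[C@@H]2C(C)(C)CCC[C@]12C | intermediate (not isolated)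
11 | (4aR,8aS)-1-[(3E)-4-iodo-3-methylbut-3-en-1-yl]-2,5,5,8a-tetramethyl-3,4,4a,5,6,7,8,8a-octahydronaphthalene | I/C=C(\C)CCC1=C(C)CC[C@@H]2C(C)(C)CCC[C@]12C | intermediate
12 | methyl (2E)-4-bromobut-2-enoate | COC(=O)/C=C/CBr | starting material
13 | methyl (2R)-2-methylbut-3-enoate | COC(=O)[C@H](C)C=C | intermediate
14 | 2-ethenyl-4,4,5,5-tetramethyl-1,3,2-dioxaborolane | C=CB1OC(C)(C)C(C)(C)O1 | starting material
15 | methyl (2R,3E)-2-methyl-4-(4,4,5,5-tetramethyl-1,3,2-dioxaborolan-2-yl)but-3-enoate | COC(=O)[C@H](C)/C=C/B1OC(C)(C)C(C)(C)O1 | intermediate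
16 | methyl (2R,3E,5E)-2,6-dimethyl-8-[(4aR,8aS)-2,5,5,8a-tetramethyl-3,4,4a,5,6,7,8,8a-octahydronaphthalen-1-yl]octa-3,5-dienoate | COC(=O)[C@H](C)/C=C/C=C(\C)CCC1=C(C)CC[C@@H]2C(C)(C)CCC[C@]12C | target

## Step count and risks

Total step count: 11. Longest linear sequence: 9 (steps 1–8 and 11); steps 9–10 build the side-chain fragment.

Steps most likely to fail:

**Step 2 (the proposed new cyclisation).** Possible failures are a stable O-cyclised enol ether, monocyclic olefins, leakage to the trans-fused isomer through a stepwise cation, or low ee. The fallback uses known chemistry, sets out from 1 and comes back to the route at 4. Shi epoxidation of 1 (fructose-derived ketone catalyst of the enantiomeric series that gives the S oxirane, KHSO5, pH 10.5 buffer, MeCN–dimethoxymethane, 0 °C, run to partial conversion for selectivity at the terminal alkene) gives (5Z)-8-[(2S)-3,3-dimethyloxiran-2-yl]-6-methyloct-5-en-2-one F1. Carbomethoxylation with 2 as in step 1 gives methyl (6Z)-9-[(2S)-3,3-dimethyloxiran-2-yl]-7-methyl-3-oxonon-6-enoate F2. Lewis-acid epoxy-polyene cyclisation (SnCl4, CH2Cl2, −78 °C), in which the oxirane centre now dictates the chair fold and the Z alkene again gives the cis fusion, gives methyl (4aS,6S,8aS)-6-hydroxy-5,5,8a-trimethyl-2-oxodecahydronaphthalene-1-carboxylate F3; its 4a descriptor reads S only because the oxygenated carbon changes the CIP ranking, the spatial arrangement being that of 4. Barton–McCombie deoxygenation through methyl (4aS,6S,8aS)-6-[(1H-imidazol-1-ylcarbonothioyl)oxy]-5,5,8a-trimethyl-2-oxodecahydronaphthalene-1-carboxylate F4 (1,1′-thiocarbonyldiimidazole, 1,2-dichloroethane, 80 °C; then Bu3SnH, AIBN, toluene, 110 °C) then gives 4.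

**Step 7 (propargylation of the hindered allylic bromide with a strongly basic dianion).** Possible failures are elimination, SN2′ attack or allene formation. The fallback sets out from 8 and comes back at 9 by way of enolate alkylation and a ketone-to-alkyne conversion. Alkylation of the sodium enolate of methyl acetoacetate (NaH, THF, 0 → 25 °C) with 8 gives methyl 2-acetyl-3-[(4aR,8aS)-2,5,5,8a-tetramethyl-3,4,4a,5,6,7,8,8a-octahydronaphthalen-1-yl]propanoate F5. Saponification and decarboxylation (NaOH, aq. MeOH; then H3O+, 60 °C) give 4-[(4aR,8aS)-2,5,5,8a-tetramethyl-3,4,4a,5,6,7,8,8a-octahydronaphthalen-1-yl]butan-2-one F6. Kinetic enolisation and phosphorylation (LiN(i-Pr)2, THF, −78 °C; ClP(O)(OEt)2) give diethyl 4-[(4aR,8aS)-2,5,5,8a-tetramethyl-3,4,4a,5,6,7,8,8a-octahydronaphthalen-1-yl]but-1-en-2-yl phosphate F7, which is eliminated in the same flask with LiN(i-Pr)2 (2.2 equiv, −78 → 25 °C) to 9.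

**Step 11 (Suzuki coupling next to a base-labile α-stereocentre).** Possible failures are epimerisation at C2, migration of the diene into conjugation with the ester, or protodeboronation. The fallback sets out from 9 and 15 and comes back at 16 by a base-free Negishi alkenyl–alkenyl coupling. Iododeboronation of 15 with retention (sodium iodide, TsN(Cl)Na, THF–H2O, 0 °C) gives methyl (2R,3E)-4-iodo-2-methylbut-3-enoate F8. Alkyne 9 is carboaluminated as in step 8 to 10, which is not iodinated but coupled directly with F8 (Pd(PPh3)4 5 mol %, ZnCl2, THF, 25 °C) to give 16.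

## Further compounds

F1 | step 2 | (5Z)-8-[(2S)-3,3-dimethyloxiran-2-yl]-6-methyloct-5-en-2-one | CC(=O)CC/C=C(/C)CC[C@@H]1OC1(C)C
F2 | step 2 | methyl (6Z)-9-[(2S)-3,3-dimethyloxiran-2-yl]-7-methyl-3-oxonon-6-enoate | COC(=O)CC(=O)CC/C=C(/C)CC[C@@H]1OC1(C)C
F3 | step 2 | methyl (4aS,6S,8aS)-6-hydroxy-5,5,8a-trimethyl-2-oxodecahydronaphthalene-1-carboxylate | COC(=O)C1C(=O)CC[C@@H]2C(C)(C)[C@@H](O)CC[C@]12C
F4 | step 2 | methyl (4aS,6S,8aS)-6-[(1H-imidazol-1-ylcarbonothioyl)oxy]-5,5,8a-trimethyl-2-oxodecahydronaphthalene-1-carboxylate | COC(=O)C1C(=O)CC[C@@H]2C(C)(C)[C@@H](OC(=S)n3ccnc3)CC[C@]12C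
F5 | step 7 | methyl 2-acetyl-3-[(4aR,8aS)-2,5,5,8a-tetramethyl-3,4,4a,5,6,7,8,8a-octahydronaphthalen-1-yl]propanoate | COC(=O)C(C(C)=O)CC1=C(C)CC[C@@H]2C(C)(C)CCC[C@]12C
F6 | step 7 | 4-[(4aR,8aS)-2,5,5,8a-tetramethyl-3,4,4a,5,6,7,8,8a-octahydronaphthalen-1-yl]butan-2-one | CC(=O)CCC1=C(C)CC[C@@H]2C(C)(C)CCC[C@]12C
F7 | step 7 | diethyl 4-[(4aR,8aS)-2,5,5,8a-tetramethyl-3,4,4a,5,6,7,8,8a-octahydronaphthalen-1-yl]but-1-en-2-yl phosphate | C=C(OP(=O)(OCC)OCC)CCC1=C(C)CC[C@@H]2C(C)(C)CCC[C@]12C
F8 | step 11 | methyl (2R,3E)-4-iodo-2-methylbut-3-enoate | COC(=O)[C@H](C)/C=C/I
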